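The route rests on disconnecting the bond between cyclopentane carbon C6, the ring CH flanked by carbinol carbon C5 and side-chain carbon C2, and C7, the first carbon of the polyene chain. In one operation a nickel-catalysed, cathodically driven decarboxylative alkenylation joins a C9 cyclopentanecarboxylic acid, activated in the flask as its N-acyloxyphthalimide, to the all-E C31 polyenyl iodide. The step exploits the C6 radical: it forgets the carboxyl configuration and is captured trans to the bulky C2 substituent and the C5 methyl, so both acid epimers converge on 6S. The acid comes from (R)-α-terpineol by ozonolytic ring cleavage, aldol ring contraction and epoxide redox isomerisation; the iodide from crocetindialdehyde.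

Key step: step 10

Remark: carotenoid locants are used (C1 = carbinol carbon of the side chain; C2, C5, C6 = ring stereocentres; C7 = first chain carbon; primed locants = open-chain end), and crocetindialdehyde 11 is assumed to be a purchasable C20 building block.

Step 1
Reactants: 1 (R)-(+)-α-terpineol
Product: 2 triethylsilyl ether of (R)-α-terpineol
Conditions: TESOTf, 2,6-lutidine, CH2Cl2, −78 °C to 0 °C
Reagents that add atoms: triethylsilyl trifluoromethanesulfonate, CC[Si](CC)(CC)OS(=O)(=O)C(F)(F)F
Why: Silylation with a silyl triflate is fast even at a tertiary carbinol, and the TES ether blocks later lactol and lactone formation with the C7 carbonyl and supplies the steric bias at C2.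

Step 2
Reactants: 2 triethylsilyl ether of (R)-α-terpineol
Product: 4 (3R)-6-oxo-3-[2-(triethylsilyloxy)propan-2-yl]heptanal, via secondary ozonide 3 (not isolated)
Conditions: O3, CH2Cl2, −78 °C; then PPh3, −78 °C to rt
Reagents that add atoms: ozone, [O-][O+]=O
Why: Ozonolysis with reductive work-up cleaves the only C=C, the ring alkene of the cyclohexene, to a methyl ketone and an aldehyde while the untouched stereocentre becomes C2 of the target.

Step 3
Reactants: 4 (3R)-6-oxo-3-[2-(triethylsilyloxy)propan-2-yl]heptanal
Product: 5 (5R)-2-methyl-5-[2-(triethylsilyloxy)propan-2-yl]cyclopent-1-ene-1-carbaldehyde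
Conditions: piperidine (cat.), AcOH (cat.), toluene, 80 °C
Reagents that add atoms: none
Why: Piperidinium acetate-mediated intramolecular aldol condensation (the enamine of the aldehyde adds to the methyl ketone and water is lost) closes the five-membered ring as the conjugated enal, the regiochemistry known for the isopropenyl analogue from limonene, and the stereocentre is not enolisable.

Step 4
Reactants: 5 (5R)-2-methyl-5-[2-(triethylsilyloxy)propan-2-yl]cyclopent-1-ene-1-carbaldehyde
Product: 6 (1S,2R,5R)-5-methyl-2-[2-(triethylsilyloxy)propan-2-yl]-6-oxabicyclo[3.1.0]hexane-1-carbaldehyde (epoxide oxygen trans to the silyloxypropyl group)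
Conditions: 30% aq. H2O2, NaOH (cat.), MeOH, 0 °C
Reagents that add atoms: hydrogen peroxide, OO
Why: In this Weitz–Scheffer nucleophilic epoxidation the reversible hydroperoxide addition at C5 and the ring closure at C6 should occur on the face opposite the bulky silyloxypropyl group on the neighbouring C2, which sets the C5 oxygen as 5R.

Step 5
Reactants: 6 (1S,2R,5R)-5-methyl-2-[2-(triethylsilyloxy)propan-2-yl]-6-oxabicyclo[3.1.0]hexane-1-carbaldehyde
Product: 7 benzyl (2R,5R)-2-hydroxy-2-methyl-5-[2-(triethylsilyloxy)propan-2-yl]cyclopentane-1-carboxylate (either or both C1 epimers)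
Conditions: 3-benzyl-4,5-dimethylthiazolium chloride (10 mol%), i-Pr2NEt (10 mol%), BnOH, CH2Cl2, 30 °C
Reagents that add atoms: benzyl alcohol, OCc1ccccc1
Why: In this N-heterocyclic carbene-catalysed internal redox esterification of an α,β-epoxy aldehyde the Breslow intermediate opens the epoxide at the C6–O bond, protonation at C6 (configuration irrelevant) gives an acyl azolium that benzyl alcohol acylates, and the C5–O bond with its configuration is retained.

Step 6
Reactants: 7 benzyl (2R,5R)-2-hydroxy-2-methyl-5-[2-(triethylsilyloxy)propan-2-yl]cyclopentane-1-carboxylate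
Product: 8 (2R,5R)-2-hydroxy-2-methyl-5-[2-(triethylsilyloxy)propan-2-yl]cyclopentane-1-carboxylic acid (C1 epimers)
Conditions: H2 (1 atm), 10% Pd/C, EtOAc, rt
Reagents that add atoms: none
Why: Hydrogenolysis of the benzyl ester under neutral conditions should free the β-hydroxy acid without base-induced retro-aldol cleavage or loss of the TES ether.

Step 7
Reactants: 9 geranyl bromide
Product: 10 diethyl [(2E)-3,7-dimethylocta-2,6-dien-1-yl]phosphonate
Conditions: P(OEt)3 (neat), 130 °C, EtBr distilled off
Reagents that add atoms: triethyl phosphite, CCOP(OCC)OCC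
Why: The Michaelis–Arbuzov reaction at the unhindered primary allylic CH2 proceeds by direct SN2 substitution and keeps the 2E geometry.

Step 8
Reactants: 10 diethyl [(2E)-3,7-dimethylocta-2,6-dien-1-yl]phosphonate, 11 crocetindialdehyde
Product: 12 apo-8'-lycopenal (all-E C30 aldehyde)
Conditions: KOtBu added to 10 and 11 (3 equiv) in THF/DMSO, −20 °C to rt, dark; excess 11 recovered, 12 crystallised
Reagents that add atoms: none
Why: Horner–Wadsworth–Emmons olefination of the allylic phosphonate anion should form the new C7'=C8' bond E-selectively, and the threefold excess of the symmetrical, non-enolisable dialdehyde holds the reaction at mono-olefination.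

Step 9
Reactants: 12 apo-8'-lycopenal
Product: 13 (1E)-C31 polyenyl iodide
Conditions: CrCl2, CHI3, THF/1,4-dioxane, 0 °C to rt, dark; used at once
Reagents that add atoms: iodoform, IC(I)I
Why: In the Takai olefination the geminal dichromium species from iodoform and CrCl2 adds to the aldehyde and eliminates to the E-alkenyl iodide, a reaction that tolerates conjugated polyenals.

Step 10
Reactants: 8 (2R,5R)-2-hydroxy-2-methyl-5-[2-(triethylsilyloxy)propan-2-yl]cyclopentane-1-carboxylic acid (1.5 equiv), 13 (1E)-C31 polyenyl iodide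
Product: 15 (all-E,2R,5R,6S)-1-O-(triethylsilyl)-2,6-cyclolycopene-1,5-diol, via N-acyloxyphthalimide ester 14 (not isolated)
Conditions: N-hydroxyphthalimide, DIC, DMAP (cat.), THF, rt; then 13, NiCl2·6H2O (20 mol%), 2,2'-bipyridine (20 mol%), DMF, RVC cathode pre-plated with Ag (from AgNO3), Mg anode, constant current, rt, dark, argon
Reagents that add atoms: N-hydroxyphthalimide, ON1C(=O)c2ccccc2C1=O (its atoms enter 14 only and none stay in 15)
Why: Cathodic reduction turns the bipyridine-ligated divalent nickel into low-valent nickel, which inserts into the carbon–iodine bond of 13 with retention of the E geometry and reduces 14 by single-electron transfer, so that 14 loses phthalimide anion and CO2 and leaves a secondary radical at ring carbon C6; the alkenylnickel species captures this radical and reductive elimination from trivalent nickel forms the C6–C7 bond. The closest known reaction type is the nickel-electrocatalysed decarboxylative alkenylation of secondary alkyl N-acyloxyphthalimides with alkenyl halides at a silver-coated cathode, including activation of the acid in the flask. No ring is closed. The only new stereocentre, C6, is controlled by the substrate: the nickel-bound chain should be delivered to the ring face opposite the 2-(triethylsilyloxy)propan-2-yl group on C2 and the methyl on C5, next to the small free C5 hydroxyl, which gives 6S from either C6 epimer of 8 (stereoconvergence). The step needs chemoselectivity for radical capture at nickel over radical addition to the polyene and over cathodic reduction of the polyene; a high nickel loading, an excess of the cheap partner 8, a low steady-state radical concentration under constant current and a cathode potential held at the nickel and phthalimide ester couples should secure it. The all-E geometry should be retained because the oxidative addition is stereoretentive and the reaction runs at room temperature in the dark.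

Step 11
Reactants: 15 (all-E,2R,5R,6S)-1-O-(triethylsilyl)-2,6-cyclolycopene-1,5-diol
Product: 16 (all-E,2R,5R,6S)-2,6-cyclolycopene-1,5-diol (CNP0169920.4)
Conditions: TBAF, THF, 0 °C to rt, dark
Reagents that add atoms: none
Why: Fluoride cleaves the Si–O bond of the tertiary TES ether under non-acidic conditions that should leave the all-E polyene and both tertiary alcohols untouched.

Compound list

1 | (R)-(+)-α-terpineol, 2-[(1R)-4-methylcyclohex-3-en-1-yl]propan-2-ol | CC1=CC[C@H](C(C)(C)O)CC1 | starting material
2 | triethyl{[2-[(1R)-4-methylcyclohex-3-en-1-yl]propan-2-yl]oxy}silane | CC1=CC[C@H](C(C)(C)O[Si](CC)(CC)CC)CC1 | intermediate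
3 | secondary ozonide of 2, (4R)-1-methyl-4-[2-(triethylsilyloxy)propan-2-yl]-7,8,9-trioxabicyclo[4.2.1]nonane (bridgehead isomers) | CC12CC[C@@H](C(C)(C)O[Si](CC)(CC)CC)CC(OO1)O2 | intermediate (not isolated)
4 | (3R)-6-oxo-3-[2-(triethylsilyloxy)propan-2-yl]heptanal | CC(=O)CC[C@H](CC=O)C(C)(C)O[Si](CC)(CC)CC | intermediate
5 | (5R)-2-methyl-5-[2-(triethylsilyloxy)propan-2-yl]cyclopent-1-ene-1-carbaldehyde | CC1=C(C=O)[C@H](C(C)(C)O[Si](CC)(CC)CC)CC1 | intermediate
6 | (1S,2R,5R)-5-methyl-2-[2-(triethylsilyloxy)propan-2-yl]-6-oxabicyclo[3.1.0]hexane-1-carbaldehyde | O=C[C@@]12O[C@]1(C)CC[C@H]2C(C)(C)O[Si](CC)(CC)CC | intermediate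
7 | benzyl (2R,5R)-2-hydroxy-2-methyl-5-[2-(triethylsilyloxy)propan-2-yl]cyclopentane-1-carboxylate (C1 not defined) | O=C(OCc1ccccc1)C1[C@](C)(O)CC[C@H]1C(C)(C)O[Si](CC)(CC)CC | intermediate
8 | (2R,5R)-2-hydroxy-2-methyl-5-[2-(triethylsilyloxy)propan-2-yl]cyclopentane-1-carboxylic acid (C1 not defined) | OC(=O)C1[C@](C)(O)CC[C@H]1C(C)(C)O[Si](CC)(CC)CC | intermediate
9 | geranyl bromide, (2E)-1-bromo-3,7-dimethylocta-2,6-diene | CC(C)=CCC/C(C)=C/CBr | starting material
10 | diethyl [(2E)-3,7-dimethylocta-2,6-dien-1-yl]phosphonate | CC(C)=CCC/C(C)=C/CP(=O)(OCC)OCC | intermediate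
11 | crocetindialdehyde, (2E,4E,6E,8E,10E,12E,14E)-2,6,11,15-tetramethylhexadeca-2,4,6,8,10,12,14-heptaenedial | O=C/C(C)=C/C=C/C(C)=C/C=C/C=C(C)/C=C/C=C(C)/C=O | starting material
12 | apo-8'-lycopenal, (2E,4E,6E,8E,10E,12E,14E,16E,18E)-2,6,11,15,19,23-hexamethyltetracosa-2,4,6,8,10,12,14,16,18,22-decaenal | CC(C)=CCC/C(C)=C/C=C/C(C)=C/C=C/C(C)=C/C=C/C=C(C)/C=C/C=C(C)/C=O | intermediate
13 | (1E,3E,5E,7E,9E,11E,13E,15E,17E,19E)-1-iodo-3,7,12,16,20,24-hexamethylpentacosa-1,3,5,7,9,11,13,15,17,19,23-undecaene | CC(C)=CCC/C(C)=C/C=C/C(C)=C/C=C/C(C)=C/C=C/C=C(C)/C=C/C=C(C)/C=C/I | intermediate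
14 | 1,3-dioxoisoindolin-2-yl (2R,5R)-2-hydroxy-2-methyl-5-[2-(triethylsilyloxy)propan-2-yl]cyclopentane-1-carboxylate (C1 not defined) | O=C(ON1C(=O)c2ccccc2C1=O)C1[C@](C)(O)CC[C@H]1C(C)(C)O[Si](CC)(CC)CC | intermediate (not isolated)
15 | (all-E,2R,5R,6S)-1-O-(triethylsilyl)-2,6-cyclolycopene-1,5-diol | CC(C)=CCC/C(C)=C/C=C/C(C)=C/C=C/C(C)=C/C=C/C=C(C)/C=C/C=C(C)/C=C/[C@H]1[C@H](C(C)(C)O[Si](CC)(CC)CC)CC[C@@]1(C)O | intermediate
16 | (all-E,2R,5R,6S)-2,6-cyclolycopene-1,5-diol | CC(C)=CCC/C(C)=C/C=C/C(C)=C/C=C/C(C)=C/C=C/C=C(C)/C=C/C=C(C)/C=C/[C@H]1[C@H](C(C)(C)O)CC[C@@]1(C)O | target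

Total step count: 11. Longest linear sequence: 8 steps (steps 1 to 6, 10 and 11, from 1).

Steps most likely to fail

Step 10. The C6 radical may add to the conjugated polyene instead of being captured at nickel, and the polyenyl iodide may be reduced or isomerised at the cathode. The fallback sets out from 8 and forms the same C6–C7 bond with a short partner that cannot intercept the radical, then builds the polyene by Wittig chemistry. Acid 8, activated as 14, is coupled under the step 10 conditions with (2E,4E)-5-iodo-3-methylpenta-2,4-dien-1-ol to give the C15 dienol (2E,4E)-5-[(1S,2R,5R)-2-hydroxy-2-methyl-5-[2-(triethylsilyloxy)propan-2-yl]cyclopentyl]-3-methylpenta-2,4-dien-1-ol F1. PPh3·HBr in CH2Cl2 at 0 °C should convert F1 into the C15 phosphonium bromide F2. The C25 partner is made separately: pseudoionone and vinylmagnesium bromide give vinyl-ψ-ionol F3, PPh3·HBr gives the ψ-C15 phosphonium bromide F4, and a Wittig reaction of F4 (NaOMe) with an excess of 2,7-dimethylocta-2,4,6-trienedial gives apo-12'-lycopenal F5. Wittig olefination of F5 with the ylide of F2 (NaOMe, CH2Cl2/MeOH), followed by thermal Z-to-E equilibration in warm heptane, comes back to the route at 15.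

Step 9. CrCl2 may reduce or pinacol-couple the polyenal by single-electron transfer, E control may be incomplete, and the iodide may degrade during the chromium work-up. The fallback sets out from 12. Ohira–Bestmann homologation (dimethyl (1-diazo-2-oxopropyl)phosphonate, K2CO3, MeOH/THF) gives the terminal enyne (3E,5E,7E,9E,11E,13E,15E,17E,19E)-3,7,12,16,20,24-hexamethylpentacosa-3,5,7,9,11,13,15,17,19,23-decaen-1-yne F6. Hydrozirconation of F6 with Cp2Zr(H)Cl (syn addition, terminal alkyne far faster than the polyene) and iodinolysis with N-iodosuccinimide at −78 °C comes back to the route at 13, with the E geometry fixed by the mechanism.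

Step 5. The carbene may add only slowly to the hindered aldehyde on the fully substituted C6, and the acyl azolium may lose the β-oxygen by elimination or open the ring by retro-aldol cleavage. The fallback sets out from 6. Pinnick oxidation (NaClO2, NaH2PO4, 2-methylbut-2-ene, t-BuOH/H2O) gives the epoxy acid (1S,2R,5R)-5-methyl-2-[2-(triethylsilyloxy)propan-2-yl]-6-oxabicyclo[3.1.0]hexane-1-carboxylic acid F7. Benzylation (BnBr, Cs2CO3, DMF) gives the benzyl epoxy ester F8. SmI2 in THF with N,N-dimethylethanolamine at −78 °C cleaves the C6–O bond by electron transfer to the ester and comes back to the route at 7.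

Further compounds

F1 | step 10 | (2E,4E)-5-[(1S,2R,5R)-2-hydroxy-2-methyl-5-[2-(triethylsilyloxy)propan-2-yl]cyclopentyl]-3-methylpenta-2,4-dien-1-ol | OC/C=C(C)/C=C/[C@H]1[C@H](C(C)(C)O[Si](CC)(CC)CC)CC[C@@]1(C)O
F2 | step 10 | [(2E,4E)-5-[(1S,2R,5R)-2-hydroxy-2-methyl-5-[2-(triethylsilyloxy)propan-2-yl]cyclopentyl]-3-methylpenta-2,4-dien-1-yl]triphenylphosphonium bromide | c1ccccc1[P+](c1ccccc1)(c1ccccc1)C/C=C(C)/C=C/[C@H]1[C@H](C(C)(C)O[Si](CC)(CC)CC)CC[C@@]1(C)O.[Br-]
F3 | step 10 | vinyl-ψ-ionol, (4E,6E)-3,7,11-trimethyldodeca-1,4,6,10-tetraen-3-ol (racemic carbinol) | C=CC(C)(O)/C=C/C=C(C)/CCC=C(C)C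
F4 | step 10 | [(2E,4E,6E)-3,7,11-trimethyldodeca-2,4,6,10-tetraen-1-yl]triphenylphosphonium bromide | CC(C)=CCC/C(C)=C/C=C/C(C)=C/C[P+](c1ccccc1)(c1ccccc1)c1ccccc1.[Br-]
F5 | step 10 | apo-12'-lycopenal (all-E C25 aldehyde) | CC(C)=CCC/C(C)=C/C=C/C(C)=C/C=C/C(C)=C/C=C/C=C(C)/C=O
F6 | step 9 | (3E,5E,7E,9E,11E,13E,15E,17E,19E)-3,7,12,16,20,24-hexamethylpentacosa-3,5,7,9,11,13,15,17,19,23-decaen-1-yne | CC(C)=CCC/C(C)=C/C=C/C(C)=C/C=C/C(C)=C/C=C/C=C(C)/C=C/C=C(C)/C#C
F7 | step 5 | (1S,2R,5R)-5-methyl-2-[2-(triethylsilyloxy)propan-2-yl]-6-oxabicyclo[3.1.0]hexane-1-carboxylic acid | OC(=O)[C@@]12O[C@]1(C)CC[C@H]2C(C)(C)O[Si](CC)(CC)CC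
F8 | step 5 | benzyl (1S,2R,5R)-5-methyl-2-[2-(triethylsilyloxy)propan-2-yl]-6-oxabicyclo[3.1.0]hexane-1-carboxylate | O=C(OCc1ccccc1)[C@@]12O[C@]1(C)CC[C@H]2C(C)(C)O[Si](CC)(CC)CC
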